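## The problem

Target 26 is a dihydrochalcone whose ring A is a pentasubstituted benzene fused to a 2,2-dimethyl-2H-pyran. Going round ring A, C4a carries the pyran carbon C4, C5 is the only CH, C6 bears the 3-(4-hydroxyphenyl)propanoyl group, C7 a free hydroxyl hydrogen-bonded to that ketone, C8 a prenyl group and C8a the pyran oxygen. The difficulty is regiochemical: four contiguous substituents on a resorcinol core, with the prenyl carbon between the two oxygens, a position that electrophilic prenylation of a 2,4-dihydroxyaryl ketone does not address cleanly. The two oxygens must also end up differentiated, one free and one in the pyran.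

Compound 26 has no stereocentre, so nothing has to be controlled or relayed. The one stereocentre met on the way, a carbinol at the future ketone carbon, is a placeholder that is carried racemic and erased by oxidation.

Several groups will not survive rough treatment. A prenyl group ortho to a phenol closes to a chroman under acid and to a chromene with quinone oxidants. The 2H-chromene is acid-labile and opens under ultraviolet light, so any photochemical step must come before the pyran. The electron-rich phenols are prone to oxidation.

The enabling feature is that C8, flanked by the oxygenated carbons C7 and C8a, is where the β-carbon of an ynol ether ends up when a vinylketene is annulated. C7, C4a, C5 and C6 map onto the vinylketene, and C8 and C8a onto the alkyne. The C7 oxygen comes from the ketene carbonyl and the C8a oxygen from the ynol ether, so the two oxygens emerge differentiated.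

## Retrosynthesis

**Pyran last.** In 26 the bonds O1–C2 and C4–C4a are cut, giving the triol ketone 23 and 3-methylbut-2-enal 24. Closing the pyran at the end keeps the photolabile chromene away from the 254 nm step and from the fluoride and oxidation steps. In 23 the regiochemistry is forced: the C7 hydroxyl has no free ortho carbon and is tied up in a hydrogen bond, while the C8a hydroxyl has exactly one free ortho carbon, C4a. A propargyl ether Claisen route would cost an extra step. The forward reaction must leave the ring B phenol and the ketone α-methylene alone.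

**Ketone from a carbinol, phenols unveiled.** No skeletal bond is cut: 23 comes from the tetraol 22 by benzylic oxidation, and 22 from the tris-silyl ether 21 by fluoride. The C6 chain is carried as a silylated carbinol because the ring is to be made from a diazo enone, and an ene-dione at that stage would not be a workable Wolff substrate. The forward oxidation must pick the benzylic carbinol out of three phenols and a prenyl alkene, which points to MnO2 and excludes quinone oxidants.

**Ring A by benzannulation.** In 21 the bonds C7–C8, C8a–C4a and C6–C7 are cut, giving the diazo enone 11 and the siloxyalkyne 16. A Diels–Alder cut (C6–C7 and C4a–C5) would leave the C7 oxygen as a methyl ether. A cut at the C6 acyl bond would leave the prenyl regiochemistry unsolved. The chosen cut halves the molecule: 11 holds ring B, the linker and C4a to C7, and 16 holds C8, C8a and the prenyl group. The forward reaction needs a clean photochemical Wolff rearrangement, a regioselective ketene–ynol ether [2+2], and tolerance of three silyl ethers and the prenyl alkene.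

**Diazo enone.** The C–N bond of 11 is traced to the methyl enone 9 by detrifluoroacetylative diazo transfer through the diketone 10, which avoids an acid chloride next to a γ-silyloxy group. The C3=C4 alkene of 9 is cut by cross-metathesis into the allylic silyl ether 7 and but-3-en-2-one 8. This saves a step over ozonolysis followed by Wittig olefination and avoids an α-silyloxy aldehyde. Compound 7 comes from the allylic alcohol 6, which is made from the aldehyde 4 and vinylmagnesium bromide 5. Aldehyde 4 comes from the silylated ester 2 through the aluminium hemiacetal 3, and 2 from commercial methyl 3-(4-hydroxyphenyl)propanoate 1.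

**Siloxyalkyne.** The triple bond of 16 is cut between the two alkyne carbons. The oxygen-bearing carbon and the prenyl chain come from the ester 13, and the other alkyne carbon from dibromomethane, through the dibromo enolate 14 and the ynolate 15 (Kowalski homologation stopped at the ynolate). Ester 13 comes from commercial 4-methylpent-3-enoic acid 12 under neutral conditions, since acid would lactonise it. This is shorter than building a skipped enyne and oxidising it.

## Roads not taken

**Alternative 1:** The cut is at both C2–CH3 bonds and O1–C2. Excess methyllithium would add twice to the lactone carbonyl of the coumarin A2, and mild acid would reclose the pyran to the bromochromenol A1. The C6 bromide would then be turned into an aryllithium and acylated with the ring B propanoyl unit.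
- Merits: ring A and the C4a–C4 bond are bought ready-made, every step is ground-state ionic chemistry, and the step count would probably be lower than that of the chosen plan.
- Weak points: A2 needs a prenyl group at C8 and a bromine at C6 beside a free phenol, and bromination in the presence of the prenyl alkene and the coumarin C3=C4 bond is not chemoselective by nature. The C7 phenoxide deactivates the lactone towards methyllithium. The acid used for cyclodehydration can also close the C8 prenyl group onto the C7 hydroxyl. The late acylation needs halogen–lithium exchange on a substrate with an acidic phenol.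
- Comparison: the chosen plan fixes the C6/C7/C8/C8a pattern by the mechanism of one step and never exposes a prenylphenol to acid or to a halogenating agent. Against that it is longer and relies on a photochemical step.

**Alternative 2:** The cut is at O1–C8a. The alkoxide of the (Z)-allylic tertiary alcohol in the fluoroarene A4 would displace the fluoride para to the aldehyde and give the chromene aldehyde A3. The aldehyde would then be extended to the ketone and the methoxymethyl ether removed.
- Merits: the pyran closure is regiochemically unambiguous and does not depend on the nucleophilicity of a phenol carbon. In this respect it is more secure than the amine-catalysed closure of the chosen plan.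
- Weak points: A4 is a pentasubstituted benzene with fluorine, prenyl, acetal, formyl and a (Z)-alkenyl carbinol, so it would take a long run of directed metalations and a semireduction. The fluoride is activated by a single para formyl group on an otherwise electron-rich ring. After A3, the side chain still needs an addition and an oxidation. The acetal must finally be cleaved with acid in the presence of the chromene and the prenyl group.
- Comparison: the chosen plan builds the same substitution pattern in one convergent step from two simple fragments and ends without acid. It has to set against this a less certain pyran closure, for which a fallback is given.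

**Alternative 3:** The cut is at C6–C7 and C4a–C5. The prenylated bis(silyloxy)diene A6 and the ynone A7 would undergo [4+2] cycloaddition, and loss of trimethylsilanol would aromatise ring A to the ketone A5.
- Merits: it is as convergent as the chosen plan, needs no light, and delivers the ketone oxidation state directly, so the carbinol detour and its oxidation disappear. This is a real advantage.
- Weak points: the C7 oxygen emerges as a methyl ether. Cleaving it beside a prenyl group, and before or after the chromene, calls for boron halides that attack both. The diene A6 is tetrasubstituted at its ketene acetal end, so the cycloaddition is hindered and a conjugate addition pathway competes.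
- Comparison: the chosen plan gives the C7 oxygen as a free phenol and the C8a oxygen as a silyl ether, so no ether cleavage is needed. It pays for this with two extra redox and deprotection operations.

Key step: step 9

Assumption: compounds 6, 7, 9, 10, 11, 17, 19, 21 and 22 are racemic at the carbinol carbon, and 18 and 20 are diastereomer mixtures. This is of no consequence, because the centre becomes the ketone carbon in step 11.

## Route

Step 1
Reactants: 1 methyl 3-(4-hydroxyphenyl)propanoate
Product: 2 methyl 3-[4-(tert-butyldimethylsilyloxy)phenyl]propanoate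
Conditions: t-BuMe2SiCl, imidazole, DMF, rt
Reagents that add atoms: tert-butyldimethylsilyl chloride, CC(C)(C)[Si](C)(C)Cl
Why: Imidazole-promoted O-silylation of a phenol; the aryl silyl ether tolerates hydride, Grignard, metathesis, amide base and light, and falls to fluoride at the end.

Step 2
Reactants: 2 methyl 3-[4-(tert-butyldimethylsilyloxy)phenyl]propanoate
Product: 4 3-[4-(tert-butyldimethylsilyloxy)phenyl]propanal, via aluminium hemiacetal 3 (not isolated)
Conditions: i-Bu2AlH (1.1 equiv), CH2Cl2, −78 °C; MeOH, aq. potassium sodium tartrate
Reagents that add atoms: diisobutylaluminium hydride, CC(C)C[AlH]CC(C)C (its aluminium is carried by 3 only)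
Why: Partial reduction of a methyl ester with i-Bu2AlH; the tetrahedral aluminium hemiacetal 3 is stable at −78 °C and releases the aldehyde only on work-up.

Step 3
Reactants: 4 3-[4-(tert-butyldimethylsilyloxy)phenyl]propanal; 5 vinylmagnesium bromide
Product: 6 rac-5-[4-(tert-butyldimethylsilyloxy)phenyl]pent-1-en-3-ol
Conditions: THF, −78 → 0 °C; aq. NH4Cl
Reagents that add atoms: none
Why: Grignard 1,2-addition to an unhindered aldehyde; the new carbinol centre is formed racemic on purpose, since it is oxidised away in step 11.

Step 4
Reactants: 6 rac-5-[4-(tert-butyldimethylsilyloxy)phenyl]pent-1-en-3-ol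
Product: 7 rac-3-(tert-butyldimethylsilyloxy)-5-[4-(tert-butyldimethylsilyloxy)phenyl]pent-1-ene
Conditions: t-BuMe2SiCl, imidazole, DMF, rt
Reagents that add atoms: tert-butyldimethylsilyl chloride, CC(C)(C)[Si](C)(C)Cl
Why: Standard silylation of a secondary allylic alcohol; the ether masks the hydroxyl from the ketene of step 9 and blocks redox isomerisation during metathesis.

Step 5
Reactants: 7 rac-3-(tert-butyldimethylsilyloxy)-5-[4-(tert-butyldimethylsilyloxy)phenyl]pent-1-ene; 8 but-3-en-2-one
Product: 9 rac-(E)-5-(tert-butyldimethylsilyloxy)-7-[4-(tert-butyldimethylsilyloxy)phenyl]hept-3-en-2-one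
Conditions: 8 (3 equiv), second-generation Hoveyda–Grubbs catalyst RuCl2(H2IMes)(=CH-C6H4-2-O-i-Pr) (5 mol %), CH2Cl2, 40 °C
Reagents that add atoms: none
Why: Olefin cross-metathesis of a protected secondary allylic ether with an electron-poor vinyl ketone, a well-used pairing that gives the conjugated (E)-enone under thermodynamic control and releases ethene.

Step 6
Reactants: 9 rac-(E)-5-(tert-butyldimethylsilyloxy)-7-[4-(tert-butyldimethylsilyloxy)phenyl]hept-3-en-2-one
Product: 11 rac-(E)-1-diazo-5-(tert-butyldimethylsilyloxy)-7-[4-(tert-butyldimethylsilyloxy)phenyl]hept-3-en-2-one, via trifluoroacetyl diketone 10 (not isolated)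
Conditions: LiN(SiMe3)2 (1.1 equiv), THF, −78 °C; CF3CO2CH2CF3; then MsN3, Et3N, H2O, MeCN, rt; product kept from light
Reagents that add atoms: methanesulfonyl azide, CS(=O)(=O)N=[N+]=[N-]; 2,2,2-trifluoroethyl trifluoroacetate, O=C(OCC(F)(F)F)C(F)(F)F (its trifluoroacetyl group is carried by 10 only)
Why: Danheiser detrifluoroacetylative diazo transfer, devised for methyl enones: kinetic enolisation on the methyl side, trifluoroacetylation to 10, then diazo transfer with loss of the trifluoroacetyl group as the sulfonamide.

Step 7
Reactants: 12 4-methylpent-3-enoic acid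
Product: 13 methyl 4-methylpent-3-enoate
Conditions: Me3SiCHN2, PhMe/MeOH (4:1), 0 °C → rt; careful concentration (volatile ester)
Reagents that add atoms: trimethylsilyldiazomethane, C[Si](C)(C)C=[N+]=[N-]
Why: Neutral methyl esterification with trimethylsilyldiazomethane; it avoids the acid-catalysed lactonisation of this γ,δ-unsaturated acid and the base-induced shift of the double bond into conjugation.

Step 8
Reactants: 13 methyl 4-methylpent-3-enoate
Product: 16 triisopropyl(5-methylhex-4-en-1-ynyloxy)silane, via dibromo enolate 14 (not isolated), via lithium ynolate 15 (not isolated)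
Conditions: CH2Br2, lithium 2,2,6,6-tetramethylpiperidide, THF, −78 °C; 13; LiN(SiMe3)2; n-BuLi, −78 °C → rt; i-Pr3SiCl, −78 °C → rt
Reagents that add atoms: dibromomethane, BrCBr; triisopropylsilyl chloride, CC(C)[Si](Cl)(C(C)C)C(C)C; lithium bis(trimethylsilyl)amide, [Li]N([Si](C)(C)C)[Si](C)(C)C (its lithium is carried by 14 and 15 only)
Why: Kowalski ester homologation stopped at the ynolate: dibromomethyllithium adds to the ester, the dibromo ketone is enolised to 14, bromine–lithium exchange triggers rearrangement to ynolate 15, and the bulky silyl chloride silylates on oxygen to give the siloxyalkyne.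

Step 9
Reactants: 11 rac-(E)-1-diazo-5-(tert-butyldimethylsilyloxy)-7-[4-(tert-butyldimethylsilyloxy)phenyl]hept-3-en-2-one; 16 triisopropyl(5-methylhex-4-en-1-ynyloxy)silane
Product: 21 rac-6-[1-(tert-butyldimethylsilyloxy)-3-[4-(tert-butyldimethylsilyloxy)phenyl]propyl]-2-(3-methylbut-2-enyl)-3-(triisopropylsilyloxy)phenol, via vinylketene 17 (not isolated), via cyclobutenone 18 (not isolated), via dienylketene 19 (not isolated), via cyclohexadienone 20 (not isolated)
Conditions: 11 (1.0 equiv), 16 (1.3 equiv), degassed ClCH2CH2Cl (0.3 M), hν (254 nm, quartz), rt; then 80 °C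
Reagents that add atoms: none
Why: Light expels dinitrogen from 11 and the alkenyl group migrates to the carbene carbon (photochemical Wolff rearrangement), giving vinylketene 17. The siloxyalkyne adds in a polar [2+2]: its prenyl-bearing β-carbon attacks the ketene carbonyl (C7–C8) and its oxygen-bearing carbon bonds to the ketene α-carbon (C8a–C4a), giving cyclobutenone 18. Reversible 4π electrocyclic opening of 18 gives dienylketene 19, whose 6π electrocyclisation forms C6–C7 and closes ring A as cyclohexadienone 20, which tautomerises to phenol 21. The closest known reaction type is the Danheiser benzannulation in its diazo ketone variant with siloxyalkynes, which gives resorcinol monosilyl ethers. Ring A is the only ring closed, in a pericyclic mode between the ketene carbon and the alkene terminus. No stereocentre is created in 21; the carbinol centre is a spectator, and the diastereomers of 18 and 20 converge. The step needs regioselectivity in the [2+2], secured by the polarity of the partners (nucleophilic alkyne β-carbon, electrophilic ketene carbonyl), and chemoselectivity for the ynol ether over the unactivated prenyl alkene; only the dienylketene isomer with the vinyl group cis to the ketene can cyclise, and reversible ring opening funnels material through it. O-acylation of the product by 17 should be slow because the new phenol is flanked on both sides.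

Step 10
Reactants: 21 rac-6-[1-(tert-butyldimethylsilyloxy)-3-[4-(tert-butyldimethylsilyloxy)phenyl]propyl]-2-(3-methylbut-2-enyl)-3-(triisopropylsilyloxy)phenol
Product: 22 rac-4-[1-hydroxy-3-(4-hydroxyphenyl)propyl]-2-(3-methylbut-2-enyl)benzene-1,3-diol
Conditions: Bu4NF (4 equiv), AcOH (4 equiv), THF, 0 °C → rt; used directly in step 11
Reagents that add atoms: none
Why: Fluoride desilylation of two aryl silyl ethers and one secondary alkyl silyl ether; the acetic acid buffer keeps the medium near neutral so that the sensitive dihydroxybenzylic alcohol is not exposed to strong base or acid.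

Step 11
Reactants: 22 rac-4-[1-hydroxy-3-(4-hydroxyphenyl)propyl]-2-(3-methylbut-2-enyl)benzene-1,3-diol
Product: 23 1-[2,4-dihydroxy-3-(3-methylbut-2-enyl)phenyl]-3-(4-hydroxyphenyl)propan-1-one
Conditions: activated MnO2 (15 equiv), acetone, rt
Reagents that add atoms: none
Why: MnO2 oxidation of a benzylic alcohol, which is selective for the activated ortho-hydroxybenzylic carbinol over phenols and isolated alkenes; the product ketone is stabilised by the hydrogen bond to the C7 hydroxyl.

Step 12
Reactants: 23 1-[2,4-dihydroxy-3-(3-methylbut-2-enyl)phenyl]-3-(4-hydroxyphenyl)propan-1-one; 24 3-methylbut-2-enal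
Product: 26 1-[7-hydroxy-2,2-dimethyl-8-(3-methylbut-2-enyl)-2H-chromen-6-yl]-3-(4-hydroxyphenyl)propan-1-one, via alkylidene dienone 25 (not isolated)
Conditions: 24 (2.5 equiv), ethylenediammonium diacetate (20 mol %), xylene, 120 °C
Reagents that add atoms: none
Why: Amine-salt-catalysed Knoevenagel-type condensation of the resorcinol carbon C4a with the enal gives dienone 25, which closes by oxa-6π electrocyclisation to the 2,2-dimethyl-2H-chromene; C4a is the only free carbon ortho to the non-chelated hydroxyl, and the isolated ring B phenol is too weak a carbon nucleophile to compete.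

## Compound list

1 | methyl 3-(4-hydroxyphenyl)propanoate | COC(=O)CCc1ccc(O)cc1 | starting material
2 | methyl 3-[4-(tert-butyldimethylsilyloxy)phenyl]propanoate | COC(=O)CCc1ccc(O[Si](C)(C)C(C)(C)C)cc1 | intermediate
3 | diisobutyl[1-methoxy-3-[4-(tert-butyldimethylsilyloxy)phenyl]propoxy]aluminium (aluminium hemiacetal, racemic) | COC(CCc1ccc(O[Si](C)(C)C(C)(C)C)cc1)O[Al](CC(C)C)CC(C)C | intermediate
4 | 3-[4-(tert-butyldimethylsilyloxy)phenyl]propanal | O=CCCc1ccc(O[Si](C)(C)C(C)(C)C)cc1 | intermediate
5 | vinylmagnesium bromide | C=C[Mg]Br | starting material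
6 | rac-5-[4-(tert-butyldimethylsilyloxy)phenyl]pent-1-en-3-ol | C=CC(O)CCc1ccc(O[Si](C)(C)C(C)(C)C)cc1 | intermediate
7 | rac-3-(tert-butyldimethylsilyloxy)-5-[4-(tert-butyldimethylsilyloxy)phenyl]pent-1-ene | C=CC(O[Si](C)(C)C(C)(C)C)CCc1ccc(O[Si](C)(C)C(C)(C)C)cc1 | intermediate
8 | but-3-en-2-one | CC(=O)C=C | starting material
9 | rac-(E)-5-(tert-butyldimethylsilyloxy)-7-[4-(tert-butyldimethylsilyloxy)phenyl]hept-3-en-2-one | CC(=O)/C=C/C(O[Si](C)(C)C(C)(C)C)CCc1ccc(O[Si](C)(C)C(C)(C)C)cc1 | intermediate
10 | rac-(E)-1,1,1-trifluoro-7-(tert-butyldimethylsilyloxy)-9-[4-(tert-butyldimethylsilyloxy)phenyl]non-5-ene-2,4-dione | O=C(CC(=O)/C=C/C(O[Si](C)(C)C(C)(C)C)CCc1ccc(O[Si](C)(C)C(C)(C)C)cc1)C(F)(F)F | intermediate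
11 | rac-(E)-1-diazo-5-(tert-butyldimethylsilyloxy)-7-[4-(tert-butyldimethylsilyloxy)phenyl]hept-3-en-2-one | [N-]=[N+]=CC(=O)/C=C/C(O[Si](C)(C)C(C)(C)C)CCc1ccc(O[Si](C)(C)C(C)(C)C)cc1 | intermediate
12 | 4-methylpent-3-enoic acid | CC(C)=CCC(=O)O | starting material
13 | methyl 4-methylpent-3-enoate | COC(=O)CC=C(C)C | intermediate
14 | lithium 1,1-dibromo-5-methylhexa-1,4-dien-2-olate | [Li+].[O-]C(CC=C(C)C)=C(Br)Br | intermediate
15 | lithium 5-methylhex-4-en-1-yn-1-olate | [Li+].[O-]C#CCC=C(C)C | intermediate
16 | triisopropyl(5-methylhex-4-en-1-ynyloxy)silane | CC(C)=CCC#CO[Si](C(C)C)(C(C)C)C(C)C | intermediate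
17 | rac-(E)-5-(tert-butyldimethylsilyloxy)-7-[4-(tert-butyldimethylsilyloxy)phenyl]hepta-1,3-dien-1-one (vinylketene) | O=C=C/C=C/C(O[Si](C)(C)C(C)(C)C)CCc1ccc(O[Si](C)(C)C(C)(C)C)cc1 | intermediate
18 | 4-[(E)-3-(tert-butyldimethylsilyloxy)-5-[4-(tert-butyldimethylsilyloxy)phenyl]pent-1-enyl]-2-(3-methylbut-2-enyl)-3-(triisopropylsilyloxy)cyclobut-2-en-1-one (diastereomer mixture) | O=C1C(CC=C(C)C)=C(O[Si](C(C)C)(C(C)C)C(C)C)C1/C=C/C(O[Si](C)(C)C(C)(C)C)CCc1ccc(O[Si](C)(C)C(C)(C)C)cc1 | intermediate
19 | rac-(3E,5E)-7-(tert-butyldimethylsilyloxy)-9-[4-(tert-butyldimethylsilyloxy)phenyl]-2-(3-methylbut-2-enyl)-3-(triisopropylsilyloxy)nona-1,3,5-trien-1-one (dienylketene, C2 and C5 cis about C3=C4) | O=C=C(CC=C(C)C)/C(O[Si](C(C)C)(C(C)C)C(C)C)=C\C=C\C(O[Si](C)(C)C(C)(C)C)CCc1ccc(O[Si](C)(C)C(C)(C)C)cc1 | intermediate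
20 | 6-[1-(tert-butyldimethylsilyloxy)-3-[4-(tert-butyldimethylsilyloxy)phenyl]propyl]-2-(3-methylbut-2-enyl)-3-(triisopropylsilyloxy)cyclohexa-2,4-dien-1-one (diastereomer mixture) | O=C1C(CC=C(C)C)=C(O[Si](C(C)C)(C(C)C)C(C)C)C=CC1C(O[Si](C)(C)C(C)(C)C)CCc1ccc(O[Si](C)(C)C(C)(C)C)cc1 | intermediate
21 | rac-6-[1-(tert-butyldimethylsilyloxy)-3-[4-(tert-butyldimethylsilyloxy)phenyl]propyl]-2-(3-methylbut-2-enyl)-3-(triisopropylsilyloxy)phenol | CC(C)=CCc1c(O)c(C(O[Si](C)(C)C(C)(C)C)CCc2ccc(O[Si](C)(C)C(C)(C)C)cc2)ccc1O[Si](C(C)C)(C(C)C)C(C)C | intermediate
22 | rac-4-[1-hydroxy-3-(4-hydroxyphenyl)propyl]-2-(3-methylbut-2-enyl)benzene-1,3-diol | CC(C)=CCc1c(O)c(C(O)CCc2ccc(O)cc2)ccc1O | intermediate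
23 | 1-[2,4-dihydroxy-3-(3-methylbut-2-enyl)phenyl]-3-(4-hydroxyphenyl)propan-1-one | CC(C)=CCc1c(O)c(C(=O)CCc2ccc(O)cc2)ccc1O | intermediate
24 | 3-methylbut-2-enal | CC(C)=CC=O | starting material
25 | 3-hydroxy-4-[3-(4-hydroxyphenyl)propanoyl]-2-(3-methylbut-2-enyl)-6-(3-methylbut-2-enylidene)cyclohexa-2,4-dien-1-one | CC(C)=CC=C1C=C(C(=O)CCc2ccc(O)cc2)C(O)=C(CC=C(C)C)C1=O | intermediate
26 | 1-[7-hydroxy-2,2-dimethyl-8-(3-methylbut-2-enyl)-2H-chromen-6-yl]-3-(4-hydroxyphenyl)propan-1-one | CC(C)=CCc1c(O)c(C(=O)CCc2ccc(O)cc2)cc2c1OC(C)(C)C=C2 | target

## Step count and risks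

Total: 12 steps. Longest linear sequence: 10 steps (steps 1–6 and 9–12, from 1). The alkyne branch (steps 7 and 8) joins at step 9.

**Step 9 (key step).** The transient aldoketene 17 may be captured inefficiently, through dimerisation or acylation of the product phenol. Secondary photoreactions are also possible, because the aryl silyl ethers and the product absorb at the irradiation wavelength. The fallback separates ketene formation from ring construction and sets out from 11.
- C-Silylation of 11 with i-Pr3SiOTf and i-Pr2NEt should give rac-(E)-1-diazo-1-(triisopropylsilyl)-5-(tert-butyldimethylsilyloxy)-7-[4-(tert-butyldimethylsilyloxy)phenyl]hept-3-en-2-one F1.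
- Photochemical Wolff rearrangement of F1 alone, at 300 nm, should give the stable, isolable silylvinylketene rac-(E)-5-(tert-butyldimethylsilyloxy)-7-[4-(tert-butyldimethylsilyloxy)phenyl]-2-(triisopropylsilyl)hepta-1,3-dien-1-one F2.
- In the dark, F2 is treated with ynolate 15, taken from the step 8 sequence before silylation. The ynolate is C-acylated (C8–C8a), the resulting 3-oxidodienylketene closes by 6π electrocyclisation (C6–C7), and a 1,3 carbon-to-oxygen silyl shift should give, after protonation, 21, where the route is rejoined.

**Step 11.** The 2,4-dihydroxybenzylic alcohol may ionise to a quinone methide and dehydrate or oligomerise before it is oxidised, and the free resorcinol may undergo oxidative coupling on MnO2. The fallback oxidises while two of the phenols are still silylated and sets out from 21.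
- HF·pyridine in THF/pyridine should cleave only the secondary alkyl silyl ether and give rac-6-[1-hydroxy-3-[4-(tert-butyldimethylsilyloxy)phenyl]propyl]-2-(3-methylbut-2-enyl)-3-(triisopropylsilyloxy)phenol F3.
- Dess–Martin periodinane buffered with NaHCO3 should oxidise the carbinol next to the single, hindered phenol to 1-[2-hydroxy-3-(3-methylbut-2-enyl)-4-(triisopropylsilyloxy)phenyl]-3-[4-(tert-butyldimethylsilyloxy)phenyl]propan-1-one F4.
- Bu4NF then removes both aryl silyl groups and returns to the route at 23.

**Step 8.** The lithium amide or the carbenoid may enolise the β,γ-unsaturated ester instead of adding to it, moving the double bond into conjugation, and the doubly activated methylene of the ynolate may be deprotonated. The fallback makes the ynolate by oxidising an acetylide and sets out from 13.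
- i-Bu2AlH at −78 °C should give 4-methylpent-3-enal F5, used at once.
- Corey–Fuchs olefination (CBr4, PPh3) should give 1,1-dibromo-5-methylhexa-1,4-diene F6.
- n-BuLi (2 equiv) should convert F6 into lithium 5-methylhex-4-en-1-yn-1-ide F7.
- In the same flask, lithium tert-butyl peroxide oxidises F7 (Julia ynolate synthesis) to ynolate 15, where the route is rejoined before silylation to 16.

**Step 12.** Condensation at C4a may be slow on the acyl-deactivated ring, so that self-condensation of the enal or reaction at the ketone α-methylene competes at the temperature needed. The fallback builds the pyran by a sigmatropic route and sets out from 23.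
- The more acidic, non-chelated C4 hydroxyl is alkylated with 3-chloro-3-methylbut-1-yne (K2CO3, KI, CuI catalyst, acetone) to give 1-[2-hydroxy-4-(2-methylbut-3-yn-2-yloxy)-3-(3-methylbut-2-enyl)phenyl]-3-(4-hydroxyphenyl)propan-1-one F8.
- Heating F8 in N,N-diethylaniline at about 180 °C should bring about the aryl propargyl ether Claisen rearrangement to the only free ortho carbon, a 1,5-hydrogen shift and oxa-6π closure, arriving directly at 26.

## Further compounds

F1 | step 9 | rac-(E)-1-diazo-1-(triisopropylsilyl)-5-(tert-butyldimethylsilyloxy)-7-[4-(tert-butyldimethylsilyloxy)phenyl]hept-3-en-2-one | [N-]=[N+]=C([Si](C(C)C)(C(C)C)C(C)C)C(=O)/C=C/C(O[Si](C)(C)C(C)(C)C)CCc1ccc(O[Si](C)(C)C(C)(C)C)cc1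
F2 | step 9 | rac-(E)-5-(tert-butyldimethylsilyloxy)-7-[4-(tert-butyldimethylsilyloxy)phenyl]-2-(triisopropylsilyl)hepta-1,3-dien-1-one | O=C=C([Si](C(C)C)(C(C)C)C(C)C)/C=C/C(O[Si](C)(C)C(C)(C)C)CCc1ccc(O[Si](C)(C)C(C)(C)C)cc1
F3 | step 11 | rac-6-[1-hydroxy-3-[4-(tert-butyldimethylsilyloxy)phenyl]propyl]-2-(3-methylbut-2-enyl)-3-(triisopropylsilyloxy)phenol | CC(C)=CCc1c(O)c(C(O)CCc2ccc(O[Si](C)(C)C(C)(C)C)cc2)ccc1O[Si](C(C)C)(C(C)C)C(C)C
F4 | step 11 | 1-[2-hydroxy-3-(3-methylbut-2-enyl)-4-(triisopropylsilyloxy)phenyl]-3-[4-(tert-butyldimethylsilyloxy)phenyl]propan-1-one | CC(C)=CCc1c(O)c(C(=O)CCc2ccc(O[Si](C)(C)C(C)(C)C)cc2)ccc1O[Si](C(C)C)(C(C)C)C(C)C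
F5 | step 8 | 4-methylpent-3-enal | CC(C)=CCC=O
F6 | step 8 | 1,1-dibromo-5-methylhexa-1,4-diene | CC(C)=CCC=C(Br)Br
F7 | step 8 | lithium 5-methylhex-4-en-1-yn-1-ide | [Li]C#CCC=C(C)C
F8 | step 12 | 1-[2-hydroxy-4-(2-methylbut-3-yn-2-yloxy)-3-(3-methylbut-2-enyl)phenyl]-3-(4-hydroxyphenyl)propan-1-one | CC(C)=CCc1c(O)c(C(=O)CCc2ccc(O)cc2)ccc1OC(C)(C)C#C
A1 | alternative 1 | 6-bromo-2,2-dimethyl-8-(3-methylbut-2-enyl)-2H-chromen-7-ol | CC(C)=CCc1c(O)c(Br)cc2c1OC(C)(C)C=C2
A2 | alternative 1 | 6-bromo-7-hydroxy-8-(3-methylbut-2-enyl)chromen-2-one | CC(C)=CCc1c(O)c(Br)cc2ccc(=O)oc12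
A3 | alternative 2 | 7-(methoxymethoxy)-2,2-dimethyl-8-(3-methylbut-2-enyl)-2H-chromene-6-carbaldehyde | CC(C)=CCc1c(OCOC)c(C=O)cc2c1OC(C)(C)C=C2
A4 | alternative 2 | 4-fluoro-5-[(Z)-3-hydroxy-3-methylbut-1-enyl]-2-(methoxymethoxy)-3-(3-methylbut-2-enyl)benzaldehyde | CC(C)=CCc1c(OCOC)c(C=O)cc(/C=C\C(C)(C)O)c1F
A5 | alternative 3 | 1-[4-hydroxy-2-methoxy-3-(3-methylbut-2-enyl)phenyl]-3-[4-(tert-butyldimethylsilyloxy)phenyl]propan-1-one | COc1c(CC=C(C)C)c(O)ccc1C(=O)CCc1ccc(O[Si](C)(C)C(C)(C)C)cc1
A6 | alternative 3 | 1-methoxy-2-(3-methylbut-2-enyl)-1,3-bis(trimethylsilyloxy)buta-1,3-diene | COC(O[Si](C)(C)C)=C(CC=C(C)C)C(=C)O[Si](C)(C)C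
A7 | alternative 3 | 5-[4-(tert-butyldimethylsilyloxy)phenyl]pent-1-yn-3-one | C#CC(=O)CCc1ccc(O[Si](C)(C)C(C)(C)C)cc1
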